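**Plan**

- **Cuts (chroman numbering):** first the O-protecting groups, then C8–C(=O) of the side chain, C3–H (alcohol back to the 3-ketone), C4–C4a of the pyran ring, O1–C2, and last C8a–O1 back to an aryl C–H of 2-methylresorcinol.
- **Enabling feature:** in ring A, C4a sits ortho to O1, ortho to the C5 oxygen and para to the C7 oxygen, so it is the best carbon nucleophile of the ring. Its partner C4 is the CH2 end of the enol ether of a C3 ketone, held within bonding distance by O1 and the fully substituted C2.
- **Forward order:** ring A is bought, and O1 is introduced by C–H borylation/oxidation. The C2–C3–C4 unit is then hung on O1 and the pyran ring closes anodically as a 3-chromanone. The 3-phenylpropanoyl chain is joined last at C8 by directed lithiation.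
- **Stereochemistry:** the single stereocentre C3 (S) comes from a catalyst-controlled Corey–Bakshi–Shibata reduction of the 3-chromanone. No later step breaks a bond at C3.

Key step: step 5

Remark: chroman numbering (O1, C2, C3, C4, C4a, C5–C8, C8a) is used for all bicyclic compounds; C3 is C5'' of the trivial name, and the [C@@H] centre of the given SMILES is read as (S).

Step 1
Reactants: 1 2-methylresorcinol (2-methylbenzene-1,3-diol)
Product: 2 1,3-bis(methoxymethoxy)-2-methylbenzene
Conditions: MOMCl (2.6 equiv), iPr2NEt (3 equiv), CH2Cl2, 0 °C → rt
Reagents that add atoms: chloromethyl methyl ether, COCCl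
Why: Williamson-type O-alkylation of both phenols with the reactive α-chloro ether should give base-stable acetals that later steer the borylation by their bulk and the lithiation by chelation.

Step 2
Reactants: 2 1,3-bis(methoxymethoxy)-2-methylbenzene
Product: 4 3,5-bis(methoxymethoxy)-4-methylphenol, via aryl pinacolboronate 3 (not isolated)
Conditions: [Ir(OMe)(cod)]2 (1.5 mol%), dtbpy (3 mol%), B2pin2 (0.6 equiv), THF, 80 °C (sealed); then aq NaOH, 30% H2O2, 0 °C → rt
Reagents that add atoms: bis(pinacolato)diboron, CC1(C)OB(OC1(C)C)B1OC(C)(C)C(C)(C)O1 (boryl group of 3 only); hydrogen peroxide, OO (phenol oxygen of 4)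
Why: Iridium-catalysed aromatic C–H borylation is sterically governed and should take the only ring C–H without an ortho substituent (para to the methyl group), after which the standard basic peroxide oxidation of the arylboronate (1,2-aryl shift from boron to oxygen) gives the phenol without harming the MOM ethers.

Step 3
Reactants: 4 3,5-bis(methoxymethoxy)-4-methylphenol; 5 3-bromo-3-methylbutan-2-one (2 equiv)
Product: 6 3-[3,5-bis(methoxymethoxy)-4-methylphenoxy]-3-methylbutan-2-one
Conditions: Cs2CO3 (2 equiv), DMF, rt → 50 °C
Reagents that add atoms: none
Why: Williamson-type substitution of a carbonyl-activated tertiary α-bromide by the caesium phenoxide, the reaction class used to alkylate phenols with 2-bromoisobutyrates, should fix the only free oxygen on the future C2, and the excess bromide covers losses by dehydrobromination.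

Step 4
Reactants: 6 3-[3,5-bis(methoxymethoxy)-4-methylphenoxy]-3-methylbutan-2-one
Product: 8 tert-butyl{3-[3,5-bis(methoxymethoxy)-4-methylphenoxy]-3-methylbut-1-en-2-yloxy}dimethylsilane, via potassium enolate 7 (not isolated)
Conditions: KN(SiMe3)2 (1.2 equiv), THF, −78 °C; then TBSCl (1.3 equiv), −78 → 0 °C; Et3N-deactivated silica
Reagents that add atoms: tert-butyldimethylsilyl chloride, CC(C)(C)[Si](C)(C)Cl; potassium hexamethyldisilazide, C[Si](C)(C)[N-][Si](C)(C)C.[K+] (potassium of 7 only)
Why: Silyl enol ether formation by deprotonation and O-silylation can only involve the methyl group because the other α-carbon is quaternary, the Lewis acid-free conditions spare the aryl MOM ethers, and the TBS group is chosen because it should survive a methanolic electrolyte.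

Step 5
Reactants: 8 tert-butyl{3-[3,5-bis(methoxymethoxy)-4-methylphenoxy]-3-methylbut-1-en-2-yloxy}dimethylsilane
Product: 9 5,7-bis(methoxymethoxy)-2,2,6-trimethylchroman-3-one
Conditions: reticulated vitreous carbon anode, Pt cathode, undivided cell, constant current 8 mA to 2.1 F/mol, 0.1 M LiClO4, 2,6-lutidine (4 equiv), MeOH/CH2Cl2 1:4, 0.03 M in 8, rt
Reagents that add atoms: none
Why: Removal of one electron at the carbon anode from the tethered donor pair (the trialkoxyarene probably goes first, but arene and enol ether radical cations lead to the same bond) joins the CH2 terminus of the enol ether to the ring carbon ortho to the aryl ether oxygen, forming C4–C4a, and a second electron transfer, loss of the ring proton to 2,6-lutidine and transfer of the silyl group to methanol then give the rearomatised 3-ketone while protons are reduced at the cathode. The closest known reaction type is the anodic coupling of silyl and alkyl enol ethers with furans and alkoxyarenes, and the electron-transfer α-arylation of terminal ketone silyl enol ethers to 2-tetralones shows the same ring topology. The pyran closes 6-endo-trig with respect to the C3=C4 enol ether, since bonding at the unsubstituted terminus keeps spin and charge on the oxygen-bearing C3, whereas a 5-exo closure would leave them on a primary carbon. No stereocentre is created. The step needs site selectivity on ring A, which the substrate secures because the two ortho carbons are related by the mirror plane through O1 and the methyl group and each is ortho, ortho and para to an oxygen, while the ipso carbon is meta to both MOM ethers and the quaternary C2 allows only the terminal enol ether and folds the tether (Thorpe–Ingold effect). It also needs chemoselectivity against further oxidation and methanol capture, which is addressed by the fast intramolecular trapping, the methanol-poor buffered medium and ending the electrolysis near the theoretical charge.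

Step 6
Reactants: 9 5,7-bis(methoxymethoxy)-2,2,6-trimethylchroman-3-one
Product: 10 (3S)-5,7-bis(methoxymethoxy)-2,2,6-trimethylchroman-3-ol
Conditions: (R)-Me-CBS [(3aR)-1-methyl-3,3-diphenyltetrahydro-1H,3H-pyrrolo[1,2-c][1,3,2]oxazaborole] (15 mol%), BH3·SMe2 (1.0 equiv), THF, −20 °C, slow addition of 9; then MeOH
Reagents that add atoms: none
Why: In this Corey–Bakshi–Shibata reduction the ketone should bind to the catalyst–borane complex with the quaternary C2 as the large and the C4 methylene as the small substituent, so that the (R)-catalyst, which turns large/small ketones of this priority pattern into (S)-alcohols, sets C3 as (S) as it does for tert-alkyl and α-quaternary cyclic ketones.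

Step 7
Reactants: 10 (3S)-5,7-bis(methoxymethoxy)-2,2,6-trimethylchroman-3-ol
Product: 11 {[(3S)-5,7-bis(methoxymethoxy)-2,2,6-trimethylchroman-3-yl]oxy}triethylsilane
Conditions: TESCl (1.5 equiv), imidazole (3 equiv), DMF, 0 °C → rt
Reagents that add atoms: chlorotriethylsilane, CC[Si](Cl)(CC)CC
Why: Standard silylation of a secondary alcohol with a silyl chloride and imidazole masks the acidic O–H before the lithiation, avoids silyl triflates that could attack aryl MOM ethers, and installs a group that falls off together with them at the end.

Step 8
Reactants: 12 3-phenylpropanoyl chloride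
Product: 13 N-methoxy-N-methyl-3-phenylpropanamide
Conditions: MeNH(OMe)·HCl (1.1 equiv), Et3N (2.2 equiv), CH2Cl2, 0 °C → rt
Reagents that add atoms: N,O-dimethylhydroxylamine hydrochloride, CNOC.Cl
Why: N-acylation of N,O-dimethylhydroxylamine by the acid chloride gives the Weinreb amide, an acyl donor that stops at the ketone stage with organolithium reagents.

Step 9
Reactants: 11 {[(3S)-5,7-bis(methoxymethoxy)-2,2,6-trimethylchroman-3-yl]oxy}triethylsilane; 13 N-methoxy-N-methyl-3-phenylpropanamide
Product: 15 1-[(3S)-5,7-bis(methoxymethoxy)-2,2,6-trimethyl-3-(triethylsilyloxy)chroman-8-yl]-3-phenylpropan-1-one, via C8 aryllithium 14 (not isolated)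
Conditions: n-BuLi (1.2 equiv), TMEDA (1.2 equiv), THF, 0 °C, 1 h; then 13 (1.3 equiv), −78 → 0 °C; aq NH4Cl
Reagents that add atoms: n-butyllithium, [Li]CCCC (lithium of 14 only)
Why: Directed ortho-metalation should remove the only aromatic hydrogen, C8–H, which lies between the chelating C7 MOM ether and O1, and the aryllithium adds once to the amide (Weinreb ketone synthesis) because the chelated adduct lasts until the quench, a sequence preferred to a Lewis acid Friedel–Crafts acylation that would strip the acetals.

Step 10
Reactants: 15 1-[(3S)-5,7-bis(methoxymethoxy)-2,2,6-trimethyl-3-(triethylsilyloxy)chroman-8-yl]-3-phenylpropan-1-one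
Product: 16 1-[(3S)-3,5,7-trihydroxy-2,2,6-trimethylchroman-8-yl]-3-phenylpropan-1-one (target)
Conditions: HCl (1 M in MeOH), 40 °C
Reagents that add atoms: none
Why: Acid-catalysed transacetalisation of the two aryl MOM ethers and methanolysis of the TES ether should free all three hydroxyl groups in one operation, and C3 keeps its configuration because its C–O bond is never broken.

**Compound list**

1 | 2-methylresorcinol | Cc1c(O)cccc1O | starting material
2 | 1,3-bis(methoxymethoxy)-2-methylbenzene | Cc1c(OCOC)cccc1OCOC | intermediate
3 | 2-[3,5-bis(methoxymethoxy)-4-methylphenyl]-4,4,5,5-tetramethyl-1,3,2-dioxaborolane (aryl pinacolboronate) | Cc1c(OCOC)cc(B2OC(C)(C)C(C)(C)O2)cc1OCOC | intermediate (not isolated)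
4 | 3,5-bis(methoxymethoxy)-4-methylphenol | Cc1c(OCOC)cc(O)cc1OCOC | intermediate
5 | 3-bromo-3-methylbutan-2-one | CC(=O)C(C)(C)Br | starting material
6 | 3-[3,5-bis(methoxymethoxy)-4-methylphenoxy]-3-methylbutan-2-one | Cc1c(OCOC)cc(OC(C)(C)C(C)=O)cc1OCOC | intermediate
7 | potassium 3-[3,5-bis(methoxymethoxy)-4-methylphenoxy]-3-methylbut-1-en-2-olate (potassium enolate) | Cc1c(OCOC)cc(OC(C)(C)C(=C)[O-])cc1OCOC.[K+] | intermediate (not isolated)
8 | tert-butyl{3-[3,5-bis(methoxymethoxy)-4-methylphenoxy]-3-methylbut-1-en-2-yloxy}dimethylsilane | Cc1c(OCOC)cc(OC(C)(C)C(=C)O[Si](C)(C)C(C)(C)C)cc1OCOC | intermediate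
9 | 5,7-bis(methoxymethoxy)-2,2,6-trimethylchroman-3-one | Cc1c(OCOC)c2c(cc1OCOC)OC(C)(C)C(=O)C2 | intermediate
10 | (3S)-5,7-bis(methoxymethoxy)-2,2,6-trimethylchroman-3-ol | Cc1c(OCOC)c2c(cc1OCOC)OC(C)(C)[C@@H](O)C2 | intermediate
11 | {[(3S)-5,7-bis(methoxymethoxy)-2,2,6-trimethylchroman-3-yl]oxy}triethylsilane | Cc1c(OCOC)c2c(cc1OCOC)OC(C)(C)[C@@H](O[Si](CC)(CC)CC)C2 | intermediate
12 | 3-phenylpropanoyl chloride | O=C(Cl)CCc1ccccc1 | starting material
13 | N-methoxy-N-methyl-3-phenylpropanamide | CON(C)C(=O)CCc1ccccc1 | intermediate
14 | [(3S)-5,7-bis(methoxymethoxy)-2,2,6-trimethyl-3-(triethylsilyloxy)chroman-8-yl]lithium (C8 aryllithium) | Cc1c(OCOC)c2c(c([Li])c1OCOC)OC(C)(C)[C@@H](O[Si](CC)(CC)CC)C2 | intermediate (not isolated)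
15 | 1-[(3S)-5,7-bis(methoxymethoxy)-2,2,6-trimethyl-3-(triethylsilyloxy)chroman-8-yl]-3-phenylpropan-1-one | Cc1c(OCOC)c2c(c(C(=O)CCc3ccccc3)c1OCOC)OC(C)(C)[C@@H](O[Si](CC)(CC)CC)C2 | intermediate
16 | 1-[(3S)-3,5,7-trihydroxy-2,2,6-trimethylchroman-8-yl]-3-phenylpropan-1-one | Cc1c(O)c2c(c(C(=O)CCc3ccccc3)c1O)OC(C)(C)[C@@H](O)C2 | target

**Step count**

Total step count: 10.
Longest linear sequence: 9 steps (steps 1–7, 9 and 10, from 2-methylresorcinol 1). Step 8 is a one-step side branch.

**Steps most likely to fail**

1. **Step 5 (anodic ring closure).**
   - What may go wrong: further oxidation of the cyclised material through its enol or its now pentasubstituted arene, capture of the radical cation by methanol before the ring closes, and solvolysis of the silyl enol ether in the electrolyte. The endo closure is also less tried in anodic couplings than exo closures, and the enolisable ketone should be carried on without storage.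
   - Fallback: the same C4–C4a bond is made by two-electron cross-coupling chemistry. It sets out from ketone 6. NBS (1 equiv, MeCN, 0 °C) should brominate one of the two equivalent ring carbons ortho to the ether oxygen to give 3-[2-bromo-3,5-bis(methoxymethoxy)-4-methylphenoxy]-3-methylbutan-2-one F1. An intramolecular palladium-catalysed ketone α-arylation (Pd2(dba)3, XPhos, NaOtBu, toluene, 80 °C), which can use only the methyl-side enolate, then closes the pyran ring and comes back to the route at chromanone 9.

2. **Step 3 (tertiary aryl ether).**
   - What may go wrong: dehydrobromination of the tertiary bromide outrunning substitution, and attachment of the oxygen at the wrong carbon through elimination followed by conjugate addition or through an oxyallyl pathway.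
   - Fallback: the quaternary carbon is built on the oxygen by a Bargellini reaction instead of displacing a tertiary halide. It sets out from phenol 4. Acetone, CHCl3 and powdered NaOH (0 °C → reflux, then careful acidification to pH 4) should give 2-[3,5-bis(methoxymethoxy)-4-methylphenoxy]-2-methylpropanoic acid F2. MeLi (2.2 equiv, THF, 0 °C) adds once to the lithium carboxylate and, after aqueous quench, comes back to the route at ketone 6.

3. **Step 6 (setting C3).**
   - What may go wrong: poor facial selectivity if the catalyst distinguishes the quaternary C2 from the benzylic C4 less well than expected, uncatalysed background reduction by free borane, and stalling through enolisation of the ketone.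
   - Fallback: control is handed from a steric small-molecule model to an enzyme active site. It sets out from chromanone 9. A ketoreductase picked from a screening panel for (S)-selectivity (NADP+, isopropanol as hydride source, phosphate buffer pH 7 with DMSO cosolvent, 30 °C) reduces the ketone and comes back to the route at alcohol 10. This detour passes through no new compound (entry F0).

**Further compounds**

F1 | step 5 | 3-[2-bromo-3,5-bis(methoxymethoxy)-4-methylphenoxy]-3-methylbutan-2-one | Cc1c(OCOC)cc(OC(C)(C)C(C)=O)c(Br)c1OCOC
F2 | step 3 | 2-[3,5-bis(methoxymethoxy)-4-methylphenoxy]-2-methylpropanoic acid | Cc1c(OCOC)cc(OC(C)(C)C(O)=O)cc1OCOC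
F0 | step 6 | none | none
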